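**Retrosynthetic overview**
- The ten-membered carbocycle is closed last, at C3=C4, by an intramolecular Horner–Wadsworth–Emmons reaction of an aldehyde with a C4 phosphonoacetate (C4–C5 made by phosphonoacetate alkylation).
- C1 (isopropenyl) comes from a trans-selective conjugate addition to a 6-substituted 5,6-dihydropyran-2-one, which is later opened by reduction to free C3–OH and C9–OH.
- That lactone comes from acryloylation and ring-closing metathesis of a homoallylic alcohol made by the key intermolecular asymmetric carbonyl allylation (C9–C10) of an α,β-epoxy aldehyde with (−)-Ipc2B(allyl).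
- The epoxy aldehyde comes from Sharpless epoxidation of a trisubstituted allylic alcohol built from but-3-yn-1-ol (hydromagnesiation/iodination, then hydroxymethylation).
- Ring order: oxirane, then a temporary six-membered lactone, then the ten-membered carbocycle.

Assumption: labels used below are C1 (isopropenyl carbon), C2, C3=C4 (C4 carries C15O2Me), C5, C6, C7–C8 (oxirane; C8 carries C14H2O), C9 (OAc), C10; PMB = 4-methoxybenzyl, TBS = tert-butyldimethylsilyl, TBDPS = tert-butyldiphenylsilyl; (−)-Ipc2B(allyl) is bought as its pentane solution. The route is a paper design and has not been run; selectivities are expectations from analogous reactions.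

**Step 1**
Reactants: 1 but-3-yn-1-ol
Product: 2 4-methoxybenzyl but-3-yn-1-yl ether
Conditions: NaH, PMBCl, Bu4NI (cat.), THF/DMF, 0 °C to rt
Reagents that add atoms: 4-methoxybenzyl chloride COc1ccc(CCl)cc1
Why: Williamson ether synthesis; the alkoxide displaces chloride and gives a C5–O protecting group that survives every step up to step 17.

**Step 2**
Reactants: 2 4-methoxybenzyl but-3-yn-1-yl ether
Product: 4 5-(4-methoxybenzyloxy)pent-2-yn-1-ol, via lithium acetylide 3 (not isolated)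
Conditions: n-BuLi, THF, −78 °C; (CH2O)n, −78 °C to rt; then H2O
Reagents that add atoms: formaldehyde (as paraformaldehyde) C=O
Why: Acetylide hydroxymethylation (1,2-addition to formaldehyde) installs C14 as the propargylic alcohol needed to direct the next step.

**Step 3**
Reactants: 4 5-(4-methoxybenzyloxy)pent-2-yn-1-ol
Product: 6 (2E)-2-iodo-5-(4-methoxybenzyloxy)pent-2-en-1-ol, via alkenylmagnesium chloride 5 (not isolated)
Conditions: i-BuMgCl (2.3 equiv), Cp2TiCl2 (5 mol%), Et2O, rt; then I2, THF, −78 to 0 °C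
Reagents that add atoms: iodine II
Why: Cp2TiCl2-catalysed hydromagnesiation adds H and Mg syn with Mg on the carbon next to the alkoxide, and iodinolysis with retention fixes the chain (C6) cis to C14H2OH.

**Step 4**
Reactants: 6 (2E)-2-iodo-5-(4-methoxybenzyloxy)pent-2-en-1-ol
Product: 7 (2E)-1-(TBS-oxy)-2-iodo-5-(PMB-oxy)pent-2-ene
Conditions: TBSCl, imidazole, CH2Cl2, rt
Reagents that add atoms: tert-butyldimethylsilyl chloride CC(C)(C)[Si](C)(C)Cl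
Why: Silylation masks the C14 hydroxyl so that only the C9 hydroxyl made next can direct the epoxidation.

**Step 5**
Reactants: 7 (2E)-1-(TBS-oxy)-2-iodo-5-(PMB-oxy)pent-2-ene
Product: 9 (2Z)-2-(TBS-oxymethyl)-5-(PMB-oxy)pent-2-en-1-ol, via alkenyllithium 8 (not isolated)
Conditions: t-BuLi (2.1 equiv), Et2O, −78 °C; (CH2O)n, −78 °C to rt; then H2O
Reagents that add atoms: formaldehyde (as paraformaldehyde) C=O
Why: Iodine–lithium exchange proceeds with retention of alkene geometry and 1,2-addition to formaldehyde installs C9 trans to the C6 chain.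

**Step 6**
Reactants: 9 (2Z)-2-(TBS-oxymethyl)-5-(PMB-oxy)pent-2-en-1-ol
Product: 10 [(2S,3R)-2-(TBS-oxymethyl)-3-(2-PMB-oxyethyl)oxiran-2-yl]methanol
Conditions: Ti(OiPr)4 (10 mol%), D-(−)-diethyl tartrate (12 mol%), t-BuOOH, 4 Å MS, CH2Cl2, −20 °C
Reagents that add atoms: tert-butyl hydroperoxide CC(C)(C)OO
Why: Sharpless asymmetric epoxidation of an achiral 2,3-E-disubstituted allylic alcohol (the best substrate class); the D-(−)-tartrate catalyst delivers oxygen to the face that gives the target C7/C8 configuration.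

**Step 7**
Reactants: 10 [(2S,3R)-2-(TBS-oxymethyl)-3-(2-PMB-oxyethyl)oxiran-2-yl]methanol
Product: 11 (2S,3R)-2-(TBS-oxymethyl)-3-(2-PMB-oxyethyl)oxirane-2-carbaldehyde
Conditions: Dess–Martin periodinane, NaHCO3, CH2Cl2, rt
Reagents that add atoms: none
Why: Dess–Martin oxidation under buffered conditions gives the epoxy aldehyde, which cannot epimerise because its α-carbon is quaternary.

**Step 8**
Reactants: 11 (2S,3R)-2-(TBS-oxymethyl)-3-(2-PMB-oxyethyl)oxirane-2-carbaldehyde; 12 (−)-B-allyldiisopinocampheylborane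
Product: 14 (1S)-1-[(2R,3R)-2-(TBS-oxymethyl)-3-(2-PMB-oxyethyl)oxiran-2-yl]but-3-en-1-ol, via borinate ester 13 (not isolated)
Conditions: Et2O, −78 °C; then H2O2, pH 7 buffer, MeOH, 0 °C
Reagents that add atoms: none
Why: Brown asymmetric allylboration (intermolecular carbonyl allylation through a chair transition state) forms the key C9–C10 bond; the (+)-α-pinene-derived reagent adds to the Si face to set 9S, and a Cornforth-type preference for attack anti to the CH2OTBS group should reinforce this.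

**Step 9**
Reactants: 14 (1S)-1-[(2R,3R)-2-(TBS-oxymethyl)-3-(2-PMB-oxyethyl)oxiran-2-yl]but-3-en-1-ol
Product: 15 (1S)-1-[(2S,3R)-2-(TBS-oxymethyl)-3-(2-PMB-oxyethyl)oxiran-2-yl]but-3-en-1-yl acrylate
Conditions: acryloyl chloride, i-Pr2NEt, DMAP (cat.), CH2Cl2, 0 °C
Reagents that add atoms: acryloyl chloride C=CC(=O)Cl
Why: O-acylation of the secondary alcohol brings in C2 and C3 and sets up the metathesis.

**Step 10**
Reactants: 15 (1S)-1-[(2S,3R)-2-(TBS-oxymethyl)-3-(2-PMB-oxyethyl)oxiran-2-yl]but-3-en-1-yl acrylate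
Product: 16 (6S)-6-[(2S,3R)-2-(TBS-oxymethyl)-3-(2-PMB-oxyethyl)oxiran-2-yl]-5,6-dihydro-2H-pyran-2-one
Conditions: second-generation Grubbs catalyst (H2IMes)(PCy3)Cl2Ru=CHPh (5 mol%), CH2Cl2 (5 mM), 40 °C
Reagents that add atoms: none
Why: Ring-closing metathesis of the allyl and acrylate termini forms the six-membered unsaturated lactone with loss of ethylene.

**Step 11**
Reactants: 16 (6S)-6-[(2S,3R)-2-(TBS-oxymethyl)-3-(2-PMB-oxyethyl)oxiran-2-yl]-5,6-dihydro-2H-pyran-2-one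
Product: 18 (4R,6S)-6-[(2S,3R)-2-(TBS-oxymethyl)-3-(2-PMB-oxyethyl)oxiran-2-yl]-4-(prop-1-en-2-yl)tetrahydro-2H-pyran-2-one, via silyl ketene acetal 17 (not isolated)
Conditions: isopropenylMgBr, CuBr·SMe2 (20 mol%), TMSCl, THF, −78 °C; then aq. NH4Cl
Reagents that add atoms: isopropenylmagnesium bromide CC(=C)[Mg]Br
Why: Copper-catalysed conjugate (Michael-type) addition occurs by axial attack on the half-chair anti to the pseudo-equatorial C6 substituent, giving the 4,6-trans lactone and thereby setting C1; at −78 °C the trisubstituted oxirane should survive.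

**Step 12**
Reactants: 18 (4R,6S)-6-[(2S,3R)-2-(TBS-oxymethyl)-3-(2-PMB-oxyethyl)oxiran-2-yl]-4-(prop-1-en-2-yl)tetrahydro-2H-pyran-2-one
Product: 19 (3S,5S)-5-[(2R,3R)-2-(TBS-oxymethyl)-3-(2-PMB-oxyethyl)oxiran-2-yl]-3-(prop-1-en-2-yl)pentane-1,5-diol
Conditions: LiBH4, THF, 0 °C
Reagents that add atoms: none
Why: Hydride reduction of the lactone opens the temporary ring to the C3/C9 diol without touching silyl ether, PMB ether or the hindered oxirane.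

**Step 13**
Reactants: 19 (3S,5S)-5-[(2R,3R)-2-(TBS-oxymethyl)-3-(2-PMB-oxyethyl)oxiran-2-yl]-3-(prop-1-en-2-yl)pentane-1,5-diol
Product: 20 (1S,3S)-5-(TBDPS-oxy)-1-[(2R,3R)-2-(TBS-oxymethyl)-3-(2-PMB-oxyethyl)oxiran-2-yl]-3-(prop-1-en-2-yl)pentan-1-ol
Conditions: TBDPSCl, imidazole, CH2Cl2, 0 °C
Reagents that add atoms: tert-butyldiphenylsilyl chloride CC(C)(C)[Si](Cl)(c1ccccc1)c1ccccc1
Why: Selective silylation of the primary C3 hydroxyl over the hindered secondary C9 hydroxyl.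

**Step 14**
Reactants: 20 (1S,3S)-5-(TBDPS-oxy)-1-[(2R,3R)-2-(TBS-oxymethyl)-3-(2-PMB-oxyethyl)oxiran-2-yl]-3-(prop-1-en-2-yl)pentan-1-ol
Product: 21 (1S,3S)-5-(TBDPS-oxy)-1-[(2R,3R)-2-(hydroxymethyl)-3-(2-PMB-oxyethyl)oxiran-2-yl]-3-(prop-1-en-2-yl)pentan-1-ol
Conditions: HF·pyridine, pyridine, THF, 0 °C
Reagents that add atoms: none
Why: Buffered HF cleaves the primary TBS ether much faster than the primary TBDPS ether, freeing C14–OH.

**Step 15**
Reactants: 21 (1S,3S)-5-(TBDPS-oxy)-1-[(2R,3R)-2-(hydroxymethyl)-3-(2-PMB-oxyethyl)oxiran-2-yl]-3-(prop-1-en-2-yl)pentan-1-ol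
Product: 22 {(2R,3R)-2-[(1S,3S)-5-(TBDPS-oxy)-1-hydroxy-3-(prop-1-en-2-yl)pentyl]-3-(2-PMB-oxyethyl)oxiran-2-yl}methyl 2-methylpropanoate
Conditions: i-PrCOCl (1.1 equiv), 2,4,6-collidine, CH2Cl2, −40 to 0 °C
Reagents that add atoms: isobutyryl chloride CC(C)C(=O)Cl
Why: Selective acylation of the primary C14 hydroxyl over the hindered secondary C9 hydroxyl; putting the primary ester on first avoids a secondary acetate sitting next to a free primary alcohol.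

**Step 16**
Reactants: 22 {(2R,3R)-2-[(1S,3S)-5-(TBDPS-oxy)-1-hydroxy-3-(prop-1-en-2-yl)pentyl]-3-(2-PMB-oxyethyl)oxiran-2-yl}methyl 2-methylpropanoate
Product: 23 {(2S,3R)-2-[(1S,3S)-1-acetoxy-5-(TBDPS-oxy)-3-(prop-1-en-2-yl)pentyl]-3-(2-PMB-oxyethyl)oxiran-2-yl}methyl 2-methylpropanoate
Conditions: Ac2O, DMAP (cat.), pyridine, rt
Reagents that add atoms: acetic anhydride CC(=O)OC(C)=O
Why: DMAP-catalysed acetylation of the remaining C9 hydroxyl with retention.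

**Step 17**
Reactants: 23 {(2S,3R)-2-[(1S,3S)-1-acetoxy-5-(TBDPS-oxy)-3-(prop-1-en-2-yl)pentyl]-3-(2-PMB-oxyethyl)oxiran-2-yl}methyl 2-methylpropanoate
Product: 24 {(2S,3R)-2-[(1S,3S)-1-acetoxy-5-(TBDPS-oxy)-3-(prop-1-en-2-yl)pentyl]-3-(2-hydroxyethyl)oxiran-2-yl}methyl 2-methylpropanoate
Conditions: DDQ, CH2Cl2/pH 7 buffer, 0 °C
Reagents that add atoms: none
Why: Oxidative PMB cleavage under neutral conditions leaves esters, silyl ether, oxirane and isopropenyl untouched.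

**Step 18**
Reactants: 24 {(2S,3R)-2-[(1S,3S)-1-acetoxy-5-(TBDPS-oxy)-3-(prop-1-en-2-yl)pentyl]-3-(2-hydroxyethyl)oxiran-2-yl}methyl 2-methylpropanoate
Product: 25 {(2S,3R)-2-[(1S,3S)-1-acetoxy-5-(TBDPS-oxy)-3-(prop-1-en-2-yl)pentyl]-3-(2-iodoethyl)oxiran-2-yl}methyl 2-methylpropanoate
Conditions: I2, PPh3, imidazole, CH2Cl2, 0 °C
Reagents that add atoms: iodine II
Why: Appel-type iodination converts the primary C5 alcohol into the iodide under near-neutral conditions.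

**Step 19**
Reactants: 25 {(2S,3R)-2-[(1S,3S)-1-acetoxy-5-(TBDPS-oxy)-3-(prop-1-en-2-yl)pentyl]-3-(2-iodoethyl)oxiran-2-yl}methyl 2-methylpropanoate
Product: 26 methyl 2-(dimethoxyphosphoryl)-4-{(2R,3S)-3-[(1S,3S)-1-acetoxy-5-(TBDPS-oxy)-3-(prop-1-en-2-yl)pentyl]-3-[(2-methylpropanoyloxy)methyl]oxiran-2-yl}butanoate (both C4 epimers)
Conditions: NaH, (MeO)2P(O)CH2CO2Me (3 equiv), DMF, 0 to 50 °C
Reagents that add atoms: trimethyl phosphonoacetate COC(=O)CP(=O)(OC)OC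
Why: SN2 alkylation of the soft phosphonoacetate anion forms C4–C5 and brings in C15; excess anion suppresses dialkylation and the C4 centre is lost in step 22.

**Step 20**
Reactants: 26 methyl 2-(dimethoxyphosphoryl)-4-{(2R,3S)-3-[(1S,3S)-1-acetoxy-5-(TBDPS-oxy)-3-(prop-1-en-2-yl)pentyl]-3-[(2-methylpropanoyloxy)methyl]oxiran-2-yl}butanoate
Product: 27 methyl 2-(dimethoxyphosphoryl)-4-{(2R,3S)-3-[(1S,3S)-1-acetoxy-5-hydroxy-3-(prop-1-en-2-yl)pentyl]-3-[(2-methylpropanoyloxy)methyl]oxiran-2-yl}butanoate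
Conditions: TBAF, AcOH, THF, rt
Reagents that add atoms: none
Why: Acetic-acid-buffered fluoride desilylation frees the C3 alcohol without ester cleavage or acyl migration.

**Step 21**
Reactants: 27 methyl 2-(dimethoxyphosphoryl)-4-{(2R,3S)-3-[(1S,3S)-1-acetoxy-5-hydroxy-3-(prop-1-en-2-yl)pentyl]-3-[(2-methylpropanoyloxy)methyl]oxiran-2-yl}butanoate
Product: 28 methyl 2-(dimethoxyphosphoryl)-4-{(2R,3S)-3-[(1S,3R)-1-acetoxy-5-oxo-3-(prop-1-en-2-yl)pentyl]-3-[(2-methylpropanoyloxy)methyl]oxiran-2-yl}butanoate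
Conditions: Dess–Martin periodinane, NaHCO3, CH2Cl2, rt
Reagents that add atoms: none
Why: Dess–Martin oxidation gives the C3 aldehyde under conditions the esters, oxirane and phosphonate tolerate.

**Step 22**
Reactants: 28 methyl 2-(dimethoxyphosphoryl)-4-{(2R,3S)-3-[(1S,3R)-1-acetoxy-5-oxo-3-(prop-1-en-2-yl)pentyl]-3-[(2-methylpropanoyloxy)methyl]oxiran-2-yl}butanoate
Product: 29 CNP0372928.1, methyl (1R,4E,7S,9S,10S)-9-acetoxy-10-[(2-methylpropanoyloxy)methyl]-7-(prop-1-en-2-yl)-11-oxabicyclo[8.1.0]undec-4-ene-4-carboxylate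
Conditions: LiCl, DBU, MeCN (1 mM, slow addition), rt
Reagents that add atoms: none
Why: Intramolecular Horner–Wadsworth–Emmons olefination (Masamune–Roush conditions, high dilution) closes the ten-membered ring; both the intrinsic preference of α-alkyl phosphonoacetates and ring strain favour CO2Me trans to C2 (the 4E, ring-cis alkene), and no stereocentre is touched.

**Compound list**
1 | but-3-yn-1-ol | C#CCCO | starting material
2 | 4-methoxybenzyl but-3-yn-1-yl ether | C#CCCOCc1ccc(OC)cc1 | intermediate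
3 | lithium acetylide of 2 | [Li]C#CCCOCc1ccc(OC)cc1 | intermediate (not isolated)
4 | 5-(4-methoxybenzyloxy)pent-2-yn-1-ol | OCC#CCCOCc1ccc(OC)cc1 | intermediate
5 | (E)-alkenylmagnesium chloride (Mg on C8 and on the alkoxide O, H and Mg syn) | Cl[Mg]OC/C([Mg]Cl)=C\CCOCc1ccc(OC)cc1 | intermediate (not isolated)
6 | (2E)-2-iodo-5-(4-methoxybenzyloxy)pent-2-en-1-ol | OC/C(I)=C\CCOCc1ccc(OC)cc1 | intermediate
7 | (2E)-1-(TBS-oxy)-2-iodo-5-(PMB-oxy)pent-2-ene | CC(C)(C)[Si](C)(C)OC/C(I)=C\CCOCc1ccc(OC)cc1 | intermediate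
8 | alkenyllithium from 7 (Li in place of I, geometry retained) | CC(C)(C)[Si](C)(C)OC/C([Li])=C\CCOCc1ccc(OC)cc1 | intermediate (not isolated)
9 | (2Z)-2-(TBS-oxymethyl)-5-(PMB-oxy)pent-2-en-1-ol | OC/C(CO[Si](C)(C)C(C)(C)C)=C/CCOCc1ccc(OC)cc1 | intermediate
10 | [(2S,3R)-2-(TBS-oxymethyl)-3-(2-PMB-oxyethyl)oxiran-2-yl]methanol | COc1ccc(COCC[C@H]2O[C@]2(CO[Si](C)(C)C(C)(C)C)CO)cc1 | intermediate
11 | (2S,3R)-2-(TBS-oxymethyl)-3-(2-PMB-oxyethyl)oxirane-2-carbaldehyde | COc1ccc(COCC[C@H]2O[C@]2(CO[Si](C)(C)C(C)(C)C)C=O)cc1 | intermediate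
12 | (−)-B-allyldiisopinocampheylborane, from (+)-α-pinene | C=CCB([C@@H]1C[C@@H]2C[C@H]([C@H]1C)C2(C)C)[C@@H]1C[C@@H]2C[C@H]([C@H]1C)C2(C)C | starting material
13 | O-diisopinocampheylboryl derivative of 14 | COc1ccc(COCC[C@H]2O[C@]2(CO[Si](C)(C)C(C)(C)C)[C@@H](OB([C@@H]3C[C@@H]4C[C@H]([C@H]3C)C4(C)C)[C@@H]3C[C@@H]4C[C@H]([C@H]3C)C4(C)C)CC=C)cc1 | intermediate (not isolated)
14 | (1S)-1-[(2R,3R)-2-(TBS-oxymethyl)-3-(2-PMB-oxyethyl)oxiran-2-yl]but-3-en-1-ol | COc1ccc(COCC[C@H]2O[C@]2(CO[Si](C)(C)C(C)(C)C)[C@@H](O)CC=C)cc1 | intermediate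
15 | (1S)-1-[(2S,3R)-2-(TBS-oxymethyl)-3-(2-PMB-oxyethyl)oxiran-2-yl]but-3-en-1-yl acrylate | COc1ccc(COCC[C@H]2O[C@]2(CO[Si](C)(C)C(C)(C)C)[C@@H](OC(=O)C=C)CC=C)cc1 | intermediate
16 | (6S)-6-[(2S,3R)-2-(TBS-oxymethyl)-3-(2-PMB-oxyethyl)oxiran-2-yl]-5,6-dihydro-2H-pyran-2-one | COc1ccc(COCC[C@H]2O[C@]2(CO[Si](C)(C)C(C)(C)C)[C@@H]3CC=CC(=O)O3)cc1 | intermediate
17 | trimethylsilyl ketene acetal of 18 | COc1ccc(COCC[C@H]2O[C@]2(CO[Si](C)(C)C(C)(C)C)[C@@H]3C[C@@H](C(C)=C)C=C(O[Si](C)(C)C)O3)cc1 | intermediate (not isolated)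
18 | (4R,6S)-6-[(2S,3R)-2-(TBS-oxymethyl)-3-(2-PMB-oxyethyl)oxiran-2-yl]-4-(prop-1-en-2-yl)tetrahydro-2H-pyran-2-one | COc1ccc(COCC[C@H]2O[C@]2(CO[Si](C)(C)C(C)(C)C)[C@@H]3C[C@@H](C(C)=C)CC(=O)O3)cc1 | intermediate
19 | (3S,5S)-5-[(2R,3R)-2-(TBS-oxymethyl)-3-(2-PMB-oxyethyl)oxiran-2-yl]-3-(prop-1-en-2-yl)pentane-1,5-diol | COc1ccc(COCC[C@H]2O[C@]2(CO[Si](C)(C)C(C)(C)C)[C@@H](O)C[C@@H](C(C)=C)CCO)cc1 | intermediate
20 | (1S,3S)-5-(TBDPS-oxy)-1-[(2R,3R)-2-(TBS-oxymethyl)-3-(2-PMB-oxyethyl)oxiran-2-yl]-3-(prop-1-en-2-yl)pentan-1-ol | COc1ccc(COCC[C@H]2O[C@]2(CO[Si](C)(C)C(C)(C)C)[C@@H](O)C[C@@H](C(C)=C)CCO[Si](c3ccccc3)(c3ccccc3)C(C)(C)C)cc1 | intermediate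
21 | (1S,3S)-5-(TBDPS-oxy)-1-[(2R,3R)-2-(hydroxymethyl)-3-(2-PMB-oxyethyl)oxiran-2-yl]-3-(prop-1-en-2-yl)pentan-1-ol | COc1ccc(COCC[C@H]2O[C@]2(CO)[C@@H](O)C[C@@H](C(C)=C)CCO[Si](c3ccccc3)(c3ccccc3)C(C)(C)C)cc1 | intermediate
22 | {(2R,3R)-2-[(1S,3S)-5-(TBDPS-oxy)-1-hydroxy-3-(prop-1-en-2-yl)pentyl]-3-(2-PMB-oxyethyl)oxiran-2-yl}methyl 2-methylpropanoate | COc1ccc(COCC[C@H]2O[C@]2(COC(=O)C(C)C)[C@@H](O)C[C@@H](C(C)=C)CCO[Si](c3ccccc3)(c3ccccc3)C(C)(C)C)cc1 | intermediate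
23 | {(2S,3R)-2-[(1S,3S)-1-acetoxy-5-(TBDPS-oxy)-3-(prop-1-en-2-yl)pentyl]-3-(2-PMB-oxyethyl)oxiran-2-yl}methyl 2-methylpropanoate | COc1ccc(COCC[C@H]2O[C@]2(COC(=O)C(C)C)[C@@H](OC(C)=O)C[C@@H](C(C)=C)CCO[Si](c3ccccc3)(c3ccccc3)C(C)(C)C)cc1 | intermediate
24 | {(2S,3R)-2-[(1S,3S)-1-acetoxy-5-(TBDPS-oxy)-3-(prop-1-en-2-yl)pentyl]-3-(2-hydroxyethyl)oxiran-2-yl}methyl 2-methylpropanoate | OCC[C@H]1O[C@]1(COC(=O)C(C)C)[C@@H](OC(C)=O)C[C@@H](C(C)=C)CCO[Si](c2ccccc2)(c2ccccc2)C(C)(C)C | intermediate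
25 | {(2S,3R)-2-[(1S,3S)-1-acetoxy-5-(TBDPS-oxy)-3-(prop-1-en-2-yl)pentyl]-3-(2-iodoethyl)oxiran-2-yl}methyl 2-methylpropanoate | ICC[C@H]1O[C@]1(COC(=O)C(C)C)[C@@H](OC(C)=O)C[C@@H](C(C)=C)CCO[Si](c2ccccc2)(c2ccccc2)C(C)(C)C | intermediate
26 | methyl 2-(dimethoxyphosphoryl)-4-{(2R,3S)-3-[(1S,3S)-1-acetoxy-5-(TBDPS-oxy)-3-(prop-1-en-2-yl)pentyl]-3-[(2-methylpropanoyloxy)methyl]oxiran-2-yl}butanoate (C4 epimers) | COC(=O)C(P(=O)(OC)OC)CC[C@H]1O[C@]1(COC(=O)C(C)C)[C@@H](OC(C)=O)C[C@@H](C(C)=C)CCO[Si](c2ccccc2)(c2ccccc2)C(C)(C)C | intermediate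
27 | methyl 2-(dimethoxyphosphoryl)-4-{(2R,3S)-3-[(1S,3S)-1-acetoxy-5-hydroxy-3-(prop-1-en-2-yl)pentyl]-3-[(2-methylpropanoyloxy)methyl]oxiran-2-yl}butanoate | COC(=O)C(P(=O)(OC)OC)CC[C@H]1O[C@]1(COC(=O)C(C)C)[C@@H](OC(C)=O)C[C@@H](C(C)=C)CCO | intermediate
28 | methyl 2-(dimethoxyphosphoryl)-4-{(2R,3S)-3-[(1S,3R)-1-acetoxy-5-oxo-3-(prop-1-en-2-yl)pentyl]-3-[(2-methylpropanoyloxy)methyl]oxiran-2-yl}butanoate | COC(=O)C(P(=O)(OC)OC)CC[C@H]1O[C@]1(COC(=O)C(C)C)[C@@H](OC(C)=O)C[C@@H](C(C)=C)CC=O | intermediate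
29 | CNP0372928.1, methyl (1R,4E,7S,9S,10S)-9-acetoxy-10-[(2-methylpropanoyloxy)methyl]-7-(prop-1-en-2-yl)-11-oxabicyclo[8.1.0]undec-4-ene-4-carboxylate | C=C(C)[C@H]1C/C=C(/C(=O)OC)CC[C@H]2O[C@]2(COC(=O)C(C)C)[C@@H](OC(C)=O)C1 | target

**Totals**
Total step count: 22. Longest linear sequence: 22 steps (from 1 to 29).

**Three steps most likely to fail, with fallbacks**

Step 22 (ten-membered ring closure): medium-ring strain and oligomerisation may defeat the intramolecular olefination. The fallback closes the same bond by ring-closing metathesis; it sets out from 26 and comes back at 29. Treating 26 with aqueous formaldehyde and K2CO3 in THF gives the 2-methylene ester F1 (olefination with formaldehyde). TBAF/AcOH then gives the alcohol F2, and Dess–Martin periodinane gives the aldehyde F3. Ph3P=CH2 (from Ph3PCH3Br and KHMDS, THF, −78 °C) gives the terminal alkene F4. Ring-closing metathesis of F4 with the second-generation Hoveyda–Grubbs catalyst (H2IMes)Cl2Ru=CH(C6H4-2-OiPr) in toluene at 80 °C and 1 mM closes C3=C4 as the strain-favoured ring-cis (4E) enoate 29.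

Step 11 (conjugate addition next to an oxirane, which also depends on the epoxy-aldehyde allylation of step 8): the organocopper/Grignard mixture may open the oxirane. The fallback installs the oxirane after C9 and C1; it sets out from 9 and comes back at 18. MnO2 in CH2Cl2 oxidises 9 to the enal F5. Allylboration with 12 at −78 °C gives the borinate F6 and, after oxidative work-up, the (S)-dienol F7. Acryloyl chloride with i-Pr2NEt gives the acrylate F8, and the second-generation Grubbs catalyst gives the dihydropyranone F9. IsopropenylMgBr with CuBr·SMe2 and TMSCl gives the silyl ketene acetal F10 and, on work-up, the trans lactone F11. HF·pyridine frees the allylic alcohol F12. Sharpless epoxidation with Ti(OiPr)4, L-(+)-diethyl tartrate and t-BuOOH, directed only by the C14 hydroxyl (the lactone oxygen cannot bind titanium), gives the epoxy alcohol F13. TBSCl with imidazole converts F13 into 18.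

Step 3 (hydromagnesiation): regiocontrol or catalyst turnover may be poor with the ether-bearing alkyne. The fallback uses hydrostannation instead; it sets out from 4 and comes back at 6. Syn-hydrostannation of 4 with Bu3SnH and PdCl2(PPh3)2 (cat.) in THF gives the proximal (E)-alkenylstannane F14 after chromatographic removal of the distal isomer. Iododestannylation of F14 with I2 in CH2Cl2 at 0 °C gives 6 with retention.

**Further compounds**
F1 | step 22 | methyl 2-methylidene-4-{(2R,3S)-3-[(1S,3S)-1-acetoxy-5-(TBDPS-oxy)-3-(prop-1-en-2-yl)pentyl]-3-[(2-methylpropanoyloxy)methyl]oxiran-2-yl}butanoate | COC(=O)C(=C)CC[C@H]1O[C@]1(COC(=O)C(C)C)[C@@H](OC(C)=O)C[C@@H](C(C)=C)CCO[Si](c2ccccc2)(c2ccccc2)C(C)(C)C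
F2 | step 22 | 5-hydroxy analogue of F1 (TBDPS removed) | COC(=O)C(=C)CC[C@H]1O[C@]1(COC(=O)C(C)C)[C@@H](OC(C)=O)C[C@@H](C(C)=C)CCO
F3 | step 22 | 5-oxo analogue of F1 (C3 aldehyde) | COC(=O)C(=C)CC[C@H]1O[C@]1(COC(=O)C(C)C)[C@@H](OC(C)=O)C[C@@H](C(C)=C)CC=O
F4 | step 22 | terminal alkene from F3 (C3 vinyl, C4 methylene ester) | COC(=O)C(=C)CC[C@H]1O[C@]1(COC(=O)C(C)C)[C@@H](OC(C)=O)C[C@@H](C(C)=C)CC=C
F5 | step 11 | (2E)-2-(TBS-oxymethyl)-5-(PMB-oxy)pent-2-enal | O=C/C(CO[Si](C)(C)C(C)(C)C)=C/CCOCc1ccc(OC)cc1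
F6 | step 11 | O-diisopinocampheylboryl derivative of F7 | C=CC[C@H](OB([C@@H]1C[C@@H]2C[C@H]([C@H]1C)C2(C)C)[C@@H]1C[C@@H]2C[C@H]([C@H]1C)C2(C)C)/C(CO[Si](C)(C)C(C)(C)C)=C/CCOCc1ccc(OC)cc1
F7 | step 11 | (3S,4E)-4-(TBS-oxymethyl)-7-(PMB-oxy)hepta-1,4-dien-3-ol | C=CC[C@H](O)/C(CO[Si](C)(C)C(C)(C)C)=C/CCOCc1ccc(OC)cc1
F8 | step 11 | acrylate of F7 | C=CC[C@H](OC(=O)C=C)/C(CO[Si](C)(C)C(C)(C)C)=C/CCOCc1ccc(OC)cc1
F9 | step 11 | (6S)-6-[(2E)-1-(TBS-oxy)-5-(PMB-oxy)pent-2-en-2-yl]-5,6-dihydro-2H-pyran-2-one | O=C1C=CC[C@@H](/C(CO[Si](C)(C)C(C)(C)C)=C/CCOCc2ccc(OC)cc2)O1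
F10 | step 11 | trimethylsilyl ketene acetal of F11 | C[Si](C)(C)OC1=C[C@H](C(C)=C)C[C@@H](/C(CO[Si](C)(C)C(C)(C)C)=C/CCOCc2ccc(OC)cc2)O1
F11 | step 11 | (4R,6S)-6-[(2E)-1-(TBS-oxy)-5-(PMB-oxy)pent-2-en-2-yl]-4-(prop-1-en-2-yl)tetrahydro-2H-pyran-2-one | O=C1C[C@H](C(C)=C)C[C@@H](/C(CO[Si](C)(C)C(C)(C)C)=C/CCOCc2ccc(OC)cc2)O1
F12 | step 11 | (4R,6S)-6-[(2E)-1-hydroxy-5-(PMB-oxy)pent-2-en-2-yl]-4-(prop-1-en-2-yl)tetrahydro-2H-pyran-2-one | O=C1C[C@H](C(C)=C)C[C@@H](/C(CO)=C/CCOCc2ccc(OC)cc2)O1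
F13 | step 11 | (4R,6S)-6-[(2S,3R)-2-(hydroxymethyl)-3-(2-PMB-oxyethyl)oxiran-2-yl]-4-(prop-1-en-2-yl)tetrahydro-2H-pyran-2-one | COc1ccc(COCC[C@H]2O[C@]2(CO)[C@@H]3C[C@@H](C(C)=C)CC(=O)O3)cc1
F14 | step 3 | (2E)-2-(tributylstannyl)-5-(PMB-oxy)pent-2-en-1-ol | OC/C([Sn](CCCC)(CCCC)CCCC)=C\CCOCc1ccc(OC)cc1
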